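Ring A is numbered C1 (CH2O-palmitoyl), C2 (aryloxy), C3 (OH), C5 (OMe). Everything rests on disconnecting the C5–O bond to a C5–H bond: in a 2,3-dioxygenated benzyl ester, C5–H is the only aromatic C–H whose two neighbours (C4, C6) both carry hydrogen, whereas each of the three C–H bonds of the 1,3,5-trisubstituted ring B lies between two substituents. One iridium-catalysed borylation with oxidation in the same flask thus delivers the missing oxygen as the only free phenol. The precursor is the benzyl palmitate with both phenols as triisopropylsilyl ethers, so that methylation and buffered fluoride cleavage, which spare the ester, finish the synthesis.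

Key step: step 6

Remark: the target has no stereocentre and no stereogenic double bond, so no step has to set configuration.
Assumption: 5-bromo-2-fluoro-3-methoxybenzaldehyde, which only the fallback for step 6 uses, is taken to be purchasable.

Step 1
Reactants: 1 2-fluoro-3-methoxybenzaldehyde; 2 3-methoxy-5-methylphenol
Product: 3 3-methoxy-2-(3-methoxy-5-methylphenoxy)benzaldehyde
Conditions: K2CO3, DMSO, 100 °C
Reagents that add atoms: none
Why: Nucleophilic aromatic substitution (addition–elimination), in which the ortho formyl group stabilises the Meisenheimer adduct, fluoride is the best leaving group for this mechanism, and the phenol has a single OH so that only one ether can form.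

Step 2
Reactants: 3 3-methoxy-2-(3-methoxy-5-methylphenoxy)benzaldehyde
Product: 4 3-hydroxy-2-(3-hydroxy-5-methylphenoxy)benzaldehyde
Conditions: BBr3 (4 equiv), CH2Cl2, −78 °C to 0 °C; then ice/H2O
Reagents that add atoms: none
Why: Lewis acid cleavage of aryl methyl ethers, in which BBr3 binds each methoxy oxygen and bromide removes the methyl group by SN2, while the diaryl ether offers no sp3 carbon for attack and the formyl group is set free unchanged from its boron complex on hydrolysis, as is usual for methoxybenzaldehydes.

Step 3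
Reactants: 4 3-hydroxy-2-(3-hydroxy-5-methylphenoxy)benzaldehyde
Product: 5 2-[3-methyl-5-(triisopropylsilyloxy)phenoxy]-3-(triisopropylsilyloxy)benzaldehyde
Conditions: iPr3SiCl (2.5 equiv), imidazole, DMF, rt
Reagents that add atoms: chlorotri(propan-2-yl)silane, CC(C)[Si](Cl)(C(C)C)C(C)C
Why: Imidazole-promoted O-silylation of both phenols, which leaves the aldehyde untouched and gives bulky ethers that should resist hydride, acylation, borylation, perborate and carbonate and that add to the shielding of the neighbouring C–H bonds.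

Step 4
Reactants: 5 2-[3-methyl-5-(triisopropylsilyloxy)phenoxy]-3-(triisopropylsilyloxy)benzaldehyde
Product: 6 [2-[3-methyl-5-(triisopropylsilyloxy)phenoxy]-3-(triisopropylsilyloxy)phenyl]methanol
Conditions: NaBH4, THF/MeOH, 0 °C
Reagents that add atoms: none
Why: Hydride reduction of an aromatic aldehyde to the benzylic alcohol, to which the aryl silyl ethers and the diaryl ether are inert at 0 °C.

Step 5
Reactants: 6 [2-[3-methyl-5-(triisopropylsilyloxy)phenoxy]-3-(triisopropylsilyloxy)phenyl]methanol; 7 hexadecanoyl chloride (palmitoyl chloride)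
Product: 8 [2-[3-methyl-5-(triisopropylsilyloxy)phenoxy]-3-(triisopropylsilyloxy)phenyl]methyl hexadecanoate
Conditions: Et3N, DMAP (cat.), CH2Cl2, 0 °C to rt
Reagents that add atoms: none
Why: DMAP-catalysed acylation (nucleophilic acyl substitution) of the primary benzylic alcohol, the only free OH in the molecule, by the acid chloride.

Step 6
Reactants: 8 [2-[3-methyl-5-(triisopropylsilyloxy)phenoxy]-3-(triisopropylsilyloxy)phenyl]methyl hexadecanoate
Product: 10 [5-hydroxy-2-[3-methyl-5-(triisopropylsilyloxy)phenoxy]-3-(triisopropylsilyloxy)phenyl]methyl hexadecanoate, via aryl pinacol boronate 9 (not isolated)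
Conditions: [Ir(OMe)(cod)]2 (2 mol%), 4,4'-di-tert-butyl-2,2'-bipyridine (4 mol%), B2pin2 (1.0 equiv), THF, 80 °C (sealed); then NaBO3·4H2O, THF/H2O, rt
Reagents that add atoms: bis(pinacolato)diboron, CC1(C)OB(OC1(C)C)B1OC(C)(C)C(C)(C)O1 (boryl group of 9); sodium perborate NaBO3·4H2O, [Na+].[Na+].O[B-]1(O)OO[B-](O)(O)OO1 (phenol oxygen of 10)
Why: A bipyridine-bound tris(boryl) complex of trivalent iridium cleaves an aromatic C–H bond and releases the aryl boronate by C–B reductive elimination, B2pin2 restoring the boryl complex; this is the standard sterically governed aromatic C–H borylation, and the second stage is the standard perborate oxidation of an aryl boronate, in which peroxide adds to boron and the aryl group migrates from boron to oxygen. No ring is closed and no stereocentre is formed. The selectivity needed is one out of six aromatic C–H bonds, and it is secured because the crowded metal centre does not insert into a C–H bond that has an ortho substituent: C6–H lies next to the acyloxymethyl carbon, C4–H next to the silyloxy group, and all three C–H bonds of ring B are flanked on both sides, which leaves C5–H alone. The bulky triisopropylsilyl groups reinforce this shielding, and the alkyl C–H bonds of the chain and of the silyl groups should be inert with this catalyst at 80 °C. The ester and the aryl silyl ethers should tolerate both the neutral borylation and the mildly basic perborate at room temperature.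

Step 7
Reactants: 10 [5-hydroxy-2-[3-methyl-5-(triisopropylsilyloxy)phenoxy]-3-(triisopropylsilyloxy)phenyl]methyl hexadecanoate
Product: 11 [5-methoxy-2-[3-methyl-5-(triisopropylsilyloxy)phenoxy]-3-(triisopropylsilyloxy)phenyl]methyl hexadecanoate
Conditions: MeI, K2CO3, acetone, rt
Reagents that add atoms: iodomethane, CI
Why: Williamson ether synthesis on the only free phenol, under anhydrous carbonate conditions that should not cleave triisopropylsilyl aryl ethers or the ester, so that no second site can be methylated.

Step 8
Reactants: 11 [5-methoxy-2-[3-methyl-5-(triisopropylsilyloxy)phenoxy]-3-(triisopropylsilyloxy)phenyl]methyl hexadecanoate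
Product: 12 Betaethrin H, [3-hydroxy-2-(3-hydroxy-5-methylphenoxy)-5-methoxyphenyl]methyl hexadecanoate
Conditions: Bu4NF (2.4 equiv), AcOH (3 equiv), THF, 0 °C
Reagents that add atoms: none
Why: Fluoride-induced Si–O cleavage driven by the strong Si–F bond, fast for aryl silyl ethers because phenoxide is a good leaving group, with acetic acid keeping the medium near neutral so that the benzylic palmitate is neither hydrolysed nor transferred to a phenoxide.

Compound list
1 | 2-fluoro-3-methoxybenzaldehyde | COc1cccc(C=O)c1F | starting material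
2 | 3-methoxy-5-methylphenol | COc1cc(C)cc(O)c1 | starting material
3 | 3-methoxy-2-(3-methoxy-5-methylphenoxy)benzaldehyde | COc1cccc(C=O)c1Oc1cc(C)cc(OC)c1 | intermediate
4 | 3-hydroxy-2-(3-hydroxy-5-methylphenoxy)benzaldehyde | O=Cc1cccc(O)c1Oc1cc(C)cc(O)c1 | intermediate
5 | 2-[3-methyl-5-(triisopropylsilyloxy)phenoxy]-3-(triisopropylsilyloxy)benzaldehyde | O=Cc1cccc(O[Si](C(C)C)(C(C)C)C(C)C)c1Oc1cc(C)cc(O[Si](C(C)C)(C(C)C)C(C)C)c1 | intermediate
6 | [2-[3-methyl-5-(triisopropylsilyloxy)phenoxy]-3-(triisopropylsilyloxy)phenyl]methanol | OCc1cccc(O[Si](C(C)C)(C(C)C)C(C)C)c1Oc1cc(C)cc(O[Si](C(C)C)(C(C)C)C(C)C)c1 | intermediate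
7 | hexadecanoyl chloride (palmitoyl chloride) | CCCCCCCCCCCCCCCC(=O)Cl | starting material
8 | [2-[3-methyl-5-(triisopropylsilyloxy)phenoxy]-3-(triisopropylsilyloxy)phenyl]methyl hexadecanoate | CCCCCCCCCCCCCCCC(=O)OCc1cccc(O[Si](C(C)C)(C(C)C)C(C)C)c1Oc1cc(C)cc(O[Si](C(C)C)(C(C)C)C(C)C)c1 | intermediate
9 | [2-[3-methyl-5-(triisopropylsilyloxy)phenoxy]-5-(4,4,5,5-tetramethyl-1,3,2-dioxaborolan-2-yl)-3-(triisopropylsilyloxy)phenyl]methyl hexadecanoate | CCCCCCCCCCCCCCCC(=O)OCc1cc(B2OC(C)(C)C(C)(C)O2)cc(O[Si](C(C)C)(C(C)C)C(C)C)c1Oc1cc(C)cc(O[Si](C(C)C)(C(C)C)C(C)C)c1 | intermediate (not isolated)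
10 | [5-hydroxy-2-[3-methyl-5-(triisopropylsilyloxy)phenoxy]-3-(triisopropylsilyloxy)phenyl]methyl hexadecanoate | CCCCCCCCCCCCCCCC(=O)OCc1cc(O)cc(O[Si](C(C)C)(C(C)C)C(C)C)c1Oc1cc(C)cc(O[Si](C(C)C)(C(C)C)C(C)C)c1 | intermediate
11 | [5-methoxy-2-[3-methyl-5-(triisopropylsilyloxy)phenoxy]-3-(triisopropylsilyloxy)phenyl]methyl hexadecanoate | CCCCCCCCCCCCCCCC(=O)OCc1cc(OC)cc(O[Si](C(C)C)(C(C)C)C(C)C)c1Oc1cc(C)cc(O[Si](C(C)C)(C(C)C)C(C)C)c1 | intermediate
12 | Betaethrin H, [3-hydroxy-2-(3-hydroxy-5-methylphenoxy)-5-methoxyphenyl]methyl hexadecanoate | CCCCCCCCCCCCCCCC(=O)OCc1cc(OC)cc(O)c1Oc1cc(C)cc(O)c1 | target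

Total step count: 8. Longest linear sequence: 8 steps (1 to 12).

Steps most likely to fail

Step 6. The borylation may stall on this electron-rich, crowded and very lipophilic arene, may spill over to a flanked C–H bond, or the ester may be attacked during the oxidative work-up. The fallback fixes the position with a halogen instead of a C–H activation. It sets out from compound 2, which is joined by the same K2CO3/DMSO substitution to 5-bromo-2-fluoro-3-methoxybenzaldehyde to give 5-bromo-3-methoxy-2-(3-methoxy-5-methylphenoxy)benzaldehyde F1. BBr3 should then give 5-bromo-3-hydroxy-2-(3-hydroxy-5-methylphenoxy)benzaldehyde F2, and iPr3SiCl/imidazole 5-bromo-2-[3-methyl-5-(triisopropylsilyloxy)phenoxy]-3-(triisopropylsilyloxy)benzaldehyde F3. NaBH4 should give [5-bromo-2-[3-methyl-5-(triisopropylsilyloxy)phenoxy]-3-(triisopropylsilyloxy)phenyl]methanol F4, and acylation with 7 [5-bromo-2-[3-methyl-5-(triisopropylsilyloxy)phenoxy]-3-(triisopropylsilyloxy)phenyl]methyl hexadecanoate F5. Miyaura borylation of F5 (PdCl2(dppf), B2pin2, KOAc, dioxane, 80 °C) comes back to the route at boronate 9, which is oxidised with NaBO3·4H2O to 10 as in the second stage of step 6.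

Step 1. Displacement at a carbon flanked by the formyl and methoxy groups may be slow, so that base-induced consumption of the aldehyde (disproportionation, condensation) takes over. The fallback replaces the addition–elimination by a copper-catalysed Ullmann-type C–O coupling. It sets out from compound 2, which is coupled with 2-bromo-3-methoxybenzaldehyde (CuI, picolinic acid, K3PO4, DMSO, 90 °C), and comes back to the route directly at compound 3; it makes no new compound (F0).

Step 2. Cleavage of the second methyl ether may remain incomplete, or the longer exposure that the double cleavage needs may lead to halogenation at the formyl carbon. The fallback removes the methyl group before the ether is built, so that the diaryl ether never carries a methyl ether. It sets out from compound 1, whose single ether is cleaved with BBr3 on the small, well-behaved fluoroaldehyde to give 2-fluoro-3-hydroxybenzaldehyde F6 (also purchasable). MOMCl/iPr2NEt should give 2-fluoro-3-(methoxymethoxy)benzaldehyde F7. Substitution with orcinol (3 equiv, K2CO3, DMSO, 100 °C) should give 2-(3-hydroxy-5-methylphenoxy)-3-(methoxymethoxy)benzaldehyde F8, and HCl in MeOH/THF at rt removes the acetal and comes back to the route at compound 4.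

Further compounds
F1 | step 6 | 5-bromo-3-methoxy-2-(3-methoxy-5-methylphenoxy)benzaldehyde | COc1cc(Br)cc(C=O)c1Oc1cc(C)cc(OC)c1
F2 | step 6 | 5-bromo-3-hydroxy-2-(3-hydroxy-5-methylphenoxy)benzaldehyde | O=Cc1cc(Br)cc(O)c1Oc1cc(C)cc(O)c1
F3 | step 6 | 5-bromo-2-[3-methyl-5-(triisopropylsilyloxy)phenoxy]-3-(triisopropylsilyloxy)benzaldehyde | O=Cc1cc(Br)cc(O[Si](C(C)C)(C(C)C)C(C)C)c1Oc1cc(C)cc(O[Si](C(C)C)(C(C)C)C(C)C)c1
F4 | step 6 | [5-bromo-2-[3-methyl-5-(triisopropylsilyloxy)phenoxy]-3-(triisopropylsilyloxy)phenyl]methanol | OCc1cc(Br)cc(O[Si](C(C)C)(C(C)C)C(C)C)c1Oc1cc(C)cc(O[Si](C(C)C)(C(C)C)C(C)C)c1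
F5 | step 6 | [5-bromo-2-[3-methyl-5-(triisopropylsilyloxy)phenoxy]-3-(triisopropylsilyloxy)phenyl]methyl hexadecanoate | CCCCCCCCCCCCCCCC(=O)OCc1cc(Br)cc(O[Si](C(C)C)(C(C)C)C(C)C)c1Oc1cc(C)cc(O[Si](C(C)C)(C(C)C)C(C)C)c1
F0 | step 1 | none | none
F6 | step 2 | 2-fluoro-3-hydroxybenzaldehyde | O=Cc1cccc(O)c1F
F7 | step 2 | 2-fluoro-3-(methoxymethoxy)benzaldehyde | COCOc1cccc(C=O)c1F
F8 | step 2 | 2-(3-hydroxy-5-methylphenoxy)-3-(methoxymethoxy)benzaldehyde | COCOc1cccc(C=O)c1Oc1cc(C)cc(O)c1
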